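**Retrosynthetic overview**
1. Feature: in ring C, C2 carries both the ring oxygen O1 and the 4-methoxyphenyl ring B, so it is a latent, well-stabilised oxocarbenium carbon, and C3–C4(=O) is a latent enolate. Ring C is therefore a constitutional isomer of a 2-aryl-4-methylene-4H-1,3-benzodioxine.
2. Key disconnection C2–C3: enantioselective O-to-C (Petasis–Ferrier) rearrangement of racemic enol acetal 13 to (2S)-flavanone 14 under a chiral silylium imidodiphosphorimidate. Rings A and B are bought, the dioxine ring is made first and then isomerised into ring C.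
3. 13 comes from benzodioxinone 12 (Cp2TiMe2 methylenation); 12 comes from salicylic acid 8 and O-silylated isovanillin 10 (silyl acetalisation).
4. 8 comes from 3,5-dimethoxyphenol: lithiation and prenylation at C4 between the two methoxy groups, then ortho-formylation and aldehyde oxidation.
5. After the key step: chelation-directed 5-O-demethylation, C3 hydroxylation anti to ring B through the silyl enol ether (sets 3R), desilylation.

Key step: step 9

Assumption: the sense of induction of the chiral anion in step 9 cannot be predicted, so a first run is to settle which enantiomer of the catalyst delivers the 2S flavanone.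

**Step 1**
Reactants: 1 3,5-dimethoxyphenol
Product: 2 (3,5-dimethoxyphenoxy)tri(propan-2-yl)silane
Conditions: TIPSCl, imidazole, DMF, rt
Reagents that add atoms: triisopropylsilyl chloride, CC(C)[Si](Cl)(C(C)C)C(C)C
Why: Imidazole-promoted O-silylation should give a bulky, non-directing aryl silyl ether that tolerates n-BuLi and shields the two positions next to it.

**Step 2**
Reactants: 2 (3,5-dimethoxyphenoxy)tri(propan-2-yl)silane; 3 prenyl bromide (1-bromo-3-methylbut-2-ene)
Product: 5 [3,5-dimethoxy-4-(3-methylbut-2-en-1-yl)phenoxy]tri(propan-2-yl)silane, via aryllithium 4 (not isolated)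
Conditions: n-BuLi, THF, 0 °C → rt; CuBr·SMe2 (10 mol %), then 3, −78 °C → rt
Reagents that add atoms: none
Why: Directed ortho-metalation should occur at the C–H flanked by both methoxy groups (most acidic, doubly chelated, remote from the bulky silyloxy group), and copper-catalysed SN2 allylation of the aryllithium at the primary carbon of prenyl bromide should give the linear prenyl arene.

**Step 3**
Reactants: 5 [3,5-dimethoxy-4-(3-methylbut-2-en-1-yl)phenoxy]tri(propan-2-yl)silane
Product: 6 3,5-dimethoxy-4-(3-methylbut-2-en-1-yl)phenol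
Conditions: TBAF, AcOH, THF, rt
Reagents that add atoms: none
Why: Fluoride-induced desilylation of an aryl silyl ether is fast and leaves the prenyl group and the methyl ethers untouched.

**Step 4**
Reactants: 6 3,5-dimethoxy-4-(3-methylbut-2-en-1-yl)phenol
Product: 7 6-hydroxy-2,4-dimethoxy-3-(3-methylbut-2-en-1-yl)benzaldehyde
Conditions: MgCl2, Et3N, (CH2O)n, MeCN, reflux; dilute HCl work-up
Reagents that add atoms: paraformaldehyde (formaldehyde unit), C=O
Why: In the magnesium-mediated ortho-formylation (Casnati–Skattebøl reaction) the magnesium phenoxide delivers formaldehyde only to the ortho carbon; the two ortho sites are equivalent, the para site is blocked, and the basic medium spares the prenyl alkene.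

**Step 5**
Reactants: 7 6-hydroxy-2,4-dimethoxy-3-(3-methylbut-2-en-1-yl)benzaldehyde
Product: 8 6-hydroxy-2,4-dimethoxy-3-(3-methylbut-2-en-1-yl)benzoic acid
Conditions: NaClO2, NaH2PO4, 2-methyl-2-butene (large excess), t-BuOH–THF–H2O, 0 °C → rt
Reagents that add atoms: sodium chlorite, [Na+].[O-]Cl=O
Why: The Pinnick (Lindgren) oxidation converts hydroxybenzaldehydes into the acids under buffered conditions, and the large excess of sacrificial trisubstituted alkene should intercept hypochlorous acid before it reaches the prenyl group or the electron-rich ring.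

**Step 6**
Reactants: 9 isovanillin (3-hydroxy-4-methoxybenzaldehyde)
Product: 10 3-(tert-butyldimethylsilyloxy)-4-methoxybenzaldehyde
Conditions: TBSCl, imidazole, DMF, rt
Reagents that add atoms: tert-butyldimethylsilyl chloride, CC(C)(C)[Si](C)(C)Cl
Why: Standard phenol silylation masks the 3'-hydroxyl as an ether that is inert to the titanium reagent and to the Lewis acids used later.

**Step 7**
Reactants: 8 6-hydroxy-2,4-dimethoxy-3-(3-methylbut-2-en-1-yl)benzoic acid; 10 3-(tert-butyldimethylsilyloxy)-4-methoxybenzaldehyde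
Product: 12 rac-2-[3-(tert-butyldimethylsilyloxy)-4-methoxyphenyl]-5,7-dimethoxy-6-(3-methylbut-2-en-1-yl)-4H-1,3-benzodioxin-4-one, via bis(trimethylsilyl) salicylate 11 (not isolated)
Conditions: HMDS, TMSCl (cat.), CH2Cl2, rt, then evaporation; 10, TMSOTf (10 mol %), CH2Cl2, −78 → −40 °C; pyridine quench
Reagents that add atoms: none
Why: In this Noyori-type silyl acetalisation, as used for 1,3-dioxan-4-ones, TMSOTf activates the aldehyde and the silyl ester and aryl silyl ether oxygens add in turn with loss of hexamethyldisiloxane; the cold aprotic medium spares the prenyl alkene, and the racemic acetal centre is erased in step 9.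

**Step 8**
Reactants: 12 rac-2-[3-(tert-butyldimethylsilyloxy)-4-methoxyphenyl]-5,7-dimethoxy-6-(3-methylbut-2-en-1-yl)-4H-1,3-benzodioxin-4-one
Product: 13 rac-2-[3-(tert-butyldimethylsilyloxy)-4-methoxyphenyl]-5,7-dimethoxy-4-methylidene-6-(3-methylbut-2-en-1-yl)-4H-1,3-benzodioxine
Conditions: Cp2TiMe2 (2.5 equiv), toluene–THF, 70 °C, dark; pentane, filtration through basic Al2O3
Reagents that add atoms: dimethyltitanocene Cp2TiMe2, C[Ti](C)(C1C=CC=C1)C1C=CC=C1
Why: In the Petasis methylenation, thermally formed Cp2Ti=CH2 converts the lactone carbonyl into the exocyclic enol ether by [2+2] addition and cycloreversion without opening the acylal, and the non-acidic work-up preserves the acid-labile enol acetal.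

**Step 9**
Reactants: 13 rac-2-[3-(tert-butyldimethylsilyloxy)-4-methoxyphenyl]-5,7-dimethoxy-4-methylidene-6-(3-methylbut-2-en-1-yl)-4H-1,3-benzodioxine
Product: 14 (2S)-2-[3-(tert-butyldimethylsilyloxy)-4-methoxyphenyl]-5,7-dimethoxy-6-(3-methylbut-2-en-1-yl)-2,3-dihydro-4H-chromen-4-one
Conditions: imidodiphosphorimidate acid HN[P(=NSO2CF3)(O2C20H10Ar2)]2 (O2C20H10Ar2 = 3,3'-diaryl-1,1'-binaphthalene-2,2'-diolate, Ar = 3,5-(CF3)2C6H3; 3 mol %, of the handedness that delivers the 2S product), CH2=C(CH3)CH2SiMe3 (10 mol %), toluene, −78 → −40 °C; Et3N quench, basic Al2O3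
Reagents that add atoms: none
Why: Proposed new method: the silylated imidodiphosphorimidate delivers Me3Si+ to the enol oxygen O3, the C2–O3 bond ionises because the cation is carried by O1 and the para-methoxyphenyl ring B, the carbon terminus of the tethered silyl enol ether adds to C2 to make C2–C3, and the C4 silyloxocarbenium ion hands the silyl group back to the anion so that the acid turns over. The closest known reaction types are the Petasis–Ferrier rearrangement of 4-methylene-1,3-dioxanes with achiral aluminium Lewis acids, the chiral-Brønsted-acid aza-Petasis–Ferrier rearrangement and silylium imidodiphosphorimidate Mukaiyama additions to oxocarbenium ions, whereas an O-aryl acetal and an enantioselective form are without precedent. Ring C closes in a 6-(enolendo)-endo-trig mode, equally describable as an oxa-6π closure of the cationic O1=C2/C8a=C4a/C4=C3 triene. The C2 stereocentre is set by the chiral anion alone, which must shield one face of the planar oxocarbenium ion during closure, and since the acetal centre of 13 is erased on ionisation both enantiomers of 13 feed the same ion pair. The step needs ionisation at C2–O3 only, return of the enol through carbon, and enantioface selection at C2: the first is secured by O1 and the 4'-methoxyphenyl group on C2, the second by irreversible C–C bond formation to a conjugated ketone (O-return merely regenerates 13), and the third rests on the confined anion, helped by the short ortho tether that fixes the s-cis geometry of the closing termini. Because both oxygens flanking the prenyl group are methylated no phenol can add to the alkene, and the slight excess of allylsilane keeps the catalyst silylated so that no proton acid hydrolyses the enol acetal.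

**Step 10**
Reactants: 14 (2S)-2-[3-(tert-butyldimethylsilyloxy)-4-methoxyphenyl]-5,7-dimethoxy-6-(3-methylbut-2-en-1-yl)-2,3-dihydro-4H-chromen-4-one
Product: 15 (2S)-2-[3-(tert-butyldimethylsilyloxy)-4-methoxyphenyl]-5-hydroxy-7-methoxy-6-(3-methylbut-2-en-1-yl)-2,3-dihydro-4H-chromen-4-one
Conditions: MgI2·OEt2 (3 equiv), THF, 55 °C, Ar; aq. Na2S2O3 work-up
Reagents that add atoms: none
Why: In this chelation-directed demethylation magnesium bridges the C4 carbonyl and the peri 5-methoxy oxygen and iodide removes that methyl group by SN2; the reagent is known to cleave 5-O-methyl ethers of prenylated flavanones without closing the prenyl group onto the phenol, and the unchelated 7- and 4'-methyl ethers and the aryl silyl ether should stay.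

**Step 11**
Reactants: 15 (2S)-2-[3-(tert-butyldimethylsilyloxy)-4-methoxyphenyl]-5-hydroxy-7-methoxy-6-(3-methylbut-2-en-1-yl)-2,3-dihydro-4H-chromen-4-one
Product: 16 (2S)-2-[3-(tert-butyldimethylsilyloxy)-4-methoxyphenyl]-7-methoxy-6-(3-methylbut-2-en-1-yl)-4,5-bis(trimethylsilyloxy)-2H-chromene
Conditions: TMSOTf (2.6 equiv), Et3N, CH2Cl2, −20 → 0 °C; pentane, cold aq. NaHCO3
Reagents that add atoms: trimethylsilyl trifluoromethanesulfonate, C[Si](C)(C)OS(=O)(=O)C(F)(F)F
Why: Soft enolisation (O-silylation of the carbonyl followed by amine deprotonation at C3) gives the silyl enol ether without a free enolate, so the E1cB ring-opening that would racemise C2 is avoided, and the 5-hydroxyl is silylated in the same operation.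

**Step 12**
Reactants: 16 (2S)-2-[3-(tert-butyldimethylsilyloxy)-4-methoxyphenyl]-7-methoxy-6-(3-methylbut-2-en-1-yl)-4,5-bis(trimethylsilyloxy)-2H-chromene
Product: 18 (2R,3R)-2-[3-(tert-butyldimethylsilyloxy)-4-methoxyphenyl]-3,5-dihydroxy-7-methoxy-6-(3-methylbut-2-en-1-yl)-2,3-dihydro-4H-chromen-4-one, via silyloxy epoxide 17 (not isolated)
Conditions: 2-(phenylsulfonyl)-3-phenyloxaziridine (1.3 equiv), CHCl3, rt → 40 °C; citric acid, MeOH–THF–H2O, 0 °C
Reagents that add atoms: 2-(phenylsulfonyl)-3-phenyloxaziridine, O=S(=O)(c1ccccc1)N1OC1c1ccccc1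
Why: In this Rubottom-type oxidation the N-sulfonyloxaziridine (Davis reagent) should transfer oxygen to the electron-rich silyl enol ether much faster than to the isolated prenyl alkene and on the C3 face opposite the C2 aryl group, so that hydrolytic opening of the silyloxy epoxide gives the 2,3-trans ketol (3R), which is also the thermodynamically preferred diastereomer.

**Step 13**
Reactants: 18 (2R,3R)-2-[3-(tert-butyldimethylsilyloxy)-4-methoxyphenyl]-3,5-dihydroxy-7-methoxy-6-(3-methylbut-2-en-1-yl)-2,3-dihydro-4H-chromen-4-one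
Product: 19 (2R,3R)-3,5-dihydroxy-2-(3-hydroxy-4-methoxyphenyl)-7-methoxy-6-(3-methylbut-2-en-1-yl)-2,3-dihydro-4H-chromen-4-one (CNP0146895.1)
Conditions: TBAF, AcOH (1:1), THF, 0 °C
Reagents that add atoms: none
Why: Acetic-acid-buffered fluoride desilylation removes the aryl silyl ether without the basic conditions that would epimerise or ring-open the dihydroflavonol and without acid strong enough to close the prenyl group onto the 5-hydroxyl.

**Compound list**
1 | 3,5-dimethoxyphenol | COc1cc(O)cc(OC)c1 | starting material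
2 | (3,5-dimethoxyphenoxy)tri(propan-2-yl)silane | COc1cc(O[Si](C(C)C)(C(C)C)C(C)C)cc(OC)c1 | intermediate
3 | prenyl bromide (1-bromo-3-methylbut-2-ene) | CC(C)=CCBr | starting material
4 | [2,6-dimethoxy-4-(triisopropylsilyloxy)phenyl]lithium (not isolated) | [Li]c1c(OC)cc(O[Si](C(C)C)(C(C)C)C(C)C)cc1OC | intermediate
5 | [3,5-dimethoxy-4-(3-methylbut-2-en-1-yl)phenoxy]tri(propan-2-yl)silane | COc1cc(O[Si](C(C)C)(C(C)C)C(C)C)cc(OC)c1CC=C(C)C | intermediate
6 | 3,5-dimethoxy-4-(3-methylbut-2-en-1-yl)phenol | COc1cc(O)cc(OC)c1CC=C(C)C | intermediate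
7 | 6-hydroxy-2,4-dimethoxy-3-(3-methylbut-2-en-1-yl)benzaldehyde | COc1cc(O)c(C=O)c(OC)c1CC=C(C)C | intermediate
8 | 6-hydroxy-2,4-dimethoxy-3-(3-methylbut-2-en-1-yl)benzoic acid | COc1cc(O)c(C(=O)O)c(OC)c1CC=C(C)C | intermediate
9 | isovanillin (3-hydroxy-4-methoxybenzaldehyde) | COc1ccc(C=O)cc1O | starting material
10 | 3-(tert-butyldimethylsilyloxy)-4-methoxybenzaldehyde | COc1ccc(C=O)cc1O[Si](C)(C)C(C)(C)C | intermediate
11 | trimethylsilyl 2,4-dimethoxy-3-(3-methylbut-2-en-1-yl)-6-(trimethylsilyloxy)benzoate (not isolated) | COc1cc(O[Si](C)(C)C)c(C(=O)O[Si](C)(C)C)c(OC)c1CC=C(C)C | intermediate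
12 | rac-2-[3-(tert-butyldimethylsilyloxy)-4-methoxyphenyl]-5,7-dimethoxy-6-(3-methylbut-2-en-1-yl)-4H-1,3-benzodioxin-4-one | COc1ccc(C2OC(=O)c3c(OC)c(CC=C(C)C)c(OC)cc3O2)cc1O[Si](C)(C)C(C)(C)C | intermediate
13 | rac-2-[3-(tert-butyldimethylsilyloxy)-4-methoxyphenyl]-5,7-dimethoxy-4-methylidene-6-(3-methylbut-2-en-1-yl)-4H-1,3-benzodioxine | C=C1OC(c2ccc(OC)c(O[Si](C)(C)C(C)(C)C)c2)Oc2cc(OC)c(CC=C(C)C)c(OC)c21 | intermediate
14 | (2S)-2-[3-(tert-butyldimethylsilyloxy)-4-methoxyphenyl]-5,7-dimethoxy-6-(3-methylbut-2-en-1-yl)-2,3-dihydro-4H-chromen-4-one | COc1ccc([C@H]2Oc3cc(OC)c(CC=C(C)C)c(OC)c3C(=O)C2)cc1O[Si](C)(C)C(C)(C)C | intermediate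
15 | (2S)-2-[3-(tert-butyldimethylsilyloxy)-4-methoxyphenyl]-5-hydroxy-7-methoxy-6-(3-methylbut-2-en-1-yl)-2,3-dihydro-4H-chromen-4-one | COc1ccc([C@H]2Oc3cc(OC)c(CC=C(C)C)c(O)c3C(=O)C2)cc1O[Si](C)(C)C(C)(C)C | intermediate
16 | (2S)-2-[3-(tert-butyldimethylsilyloxy)-4-methoxyphenyl]-7-methoxy-6-(3-methylbut-2-en-1-yl)-4,5-bis(trimethylsilyloxy)-2H-chromene | COc1ccc([C@H]2Oc3cc(OC)c(CC=C(C)C)c(O[Si](C)(C)C)c3C(O[Si](C)(C)C)=C2)cc1O[Si](C)(C)C(C)(C)C | intermediate
17 | 3,4-epoxide of 16, oxirane oxygen on the face opposite the C2 aryl group, C4 keeping its trimethylsilyloxy group (not isolated) | COc1ccc([C@H]2Oc3cc(OC)c(CC=C(C)C)c(O[Si](C)(C)C)c3[C@]4(O[Si](C)(C)C)O[C@H]24)cc1O[Si](C)(C)C(C)(C)C | intermediate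
18 | (2R,3R)-2-[3-(tert-butyldimethylsilyloxy)-4-methoxyphenyl]-3,5-dihydroxy-7-methoxy-6-(3-methylbut-2-en-1-yl)-2,3-dihydro-4H-chromen-4-one | COc1ccc([C@H]2Oc3cc(OC)c(CC=C(C)C)c(O)c3C(=O)[C@@H]2O)cc1O[Si](C)(C)C(C)(C)C | intermediate
19 | (2R,3R)-3,5-dihydroxy-2-(3-hydroxy-4-methoxyphenyl)-7-methoxy-6-(3-methylbut-2-en-1-yl)-2,3-dihydro-4H-chromen-4-one | COc1ccc([C@H]2Oc3cc(OC)c(CC=C(C)C)c(O)c3C(=O)[C@@H]2O)cc1O | target

**Totals**
Total step count: 13. Longest linear sequence: 12 steps (steps 1–5, then 7–13; step 6 is the one-step side branch).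

**Steps most likely to fail**

Step 9 (Proposed new method). The ionised pair may close with poor enantioface discrimination. The silyl group may also stay on the basic product carbonyl so that the catalyst does not turn over, or a leak of proton acid may hydrolyse the enol acetal. The fallback uses known chemistry, sets out from acid 8 and returns at flavanone 14. Excess MeLi (THF, 0 °C → rt) should convert 8 into the methyl ketone 1-[6-hydroxy-2,4-dimethoxy-3-(3-methylbut-2-en-1-yl)phenyl]ethan-1-one F1. DMF dimethyl acetal (toluene, 90 °C) should give the enaminone (2E)-3-(dimethylamino)-1-[6-hydroxy-2,4-dimethoxy-3-(3-methylbut-2-en-1-yl)phenyl]prop-2-en-1-one F2, which should close in acetic acid at 60 °C to the chromone 5,7-dimethoxy-6-(3-methylbut-2-en-1-yl)-4H-chromen-4-one F3. Rhodium-catalysed asymmetric 1,4-addition of commercial [3-(tert-butyldimethylsilyloxy)-4-methoxyphenyl]boronic acid to F3 should then give 14. The catalyst would be [Rh(OH)(C8H12)]2 (C8H12 = cycloocta-1,5-diene) with the electron-poor atropisomeric bisphosphine MeO-F12-BIPHEP, in the enantiomer that gives 2S, in toluene at rt to 50 °C.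

Step 10. The C2 configuration may erode through reversible ring-opening of the magnesium-chelated flavanone at 55 °C, or the freed 5-hydroxyl may add to the neighbouring prenyl alkene under adventitious acid. The fallback sets out from 14 and returns at 18: the 5-methyl ether is carried through the C3 oxidation and removed last, at low temperature, so that the phenol next to the prenyl group is released only one step before the end. TMSOTf/Et3N should give the silyl enol ether (2S)-2-[3-(tert-butyldimethylsilyloxy)-4-methoxyphenyl]-5,7-dimethoxy-6-(3-methylbut-2-en-1-yl)-4-(trimethylsilyloxy)-2H-chromene F4. The oxaziridine of step 12 should convert it through the silyloxy epoxide of F4 (oxirane oxygen anti to the C2 aryl group) F5 into, after citric acid work-up, the ketol (2R,3R)-2-[3-(tert-butyldimethylsilyloxy)-4-methoxyphenyl]-3-hydroxy-5,7-dimethoxy-6-(3-methylbut-2-en-1-yl)-2,3-dihydro-4H-chromen-4-one F6. BCl3 (CH2Cl2, −78 °C, 2,6-di-tert-butylpyridine as proton scavenger, cold aq. NaHCO3 quench) should then cleave only the boron-chelated 5-methyl ether to give 18. Steps 11 and 12 are then skipped and step 13 follows.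

Step 12. Oxygen transfer from the oxaziridine may be slow, which would allow hydrolysis of the enol ether back to 15, some oxidation of the prenyl alkene on warming, or incomplete facial selectivity. The fallback sets out from 16 and returns at 18. An O-selective nitroso aldol reaction with nitrosobenzene (Et3SiOTf cat., CH2Cl2, −78 °C, where an ene reaction with the prenyl group should not compete) should give, after aqueous work-up, the aminooxy ketone (2R,3R)-3-(anilinooxy)-2-[3-(tert-butyldimethylsilyloxy)-4-methoxyphenyl]-5-hydroxy-7-methoxy-6-(3-methylbut-2-en-1-yl)-2,3-dihydro-4H-chromen-4-one F7. Its N–O bond is then cleaved with Zn dust in AcOH–THF at 0 °C to give 18.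

**Further compounds**
F1 | step 9 | 1-[6-hydroxy-2,4-dimethoxy-3-(3-methylbut-2-en-1-yl)phenyl]ethan-1-one | COc1cc(O)c(C(C)=O)c(OC)c1CC=C(C)C
F2 | step 9 | (2E)-3-(dimethylamino)-1-[6-hydroxy-2,4-dimethoxy-3-(3-methylbut-2-en-1-yl)phenyl]prop-2-en-1-one | COc1cc(O)c(C(=O)/C=C/N(C)C)c(OC)c1CC=C(C)C
F3 | step 9 | 5,7-dimethoxy-6-(3-methylbut-2-en-1-yl)-4H-chromen-4-one | COc1cc2occc(=O)c2c(OC)c1CC=C(C)C
F4 | step 10 | (2S)-2-[3-(tert-butyldimethylsilyloxy)-4-methoxyphenyl]-5,7-dimethoxy-6-(3-methylbut-2-en-1-yl)-4-(trimethylsilyloxy)-2H-chromene | COc1ccc([C@H]2Oc3cc(OC)c(CC=C(C)C)c(OC)c3C(O[Si](C)(C)C)=C2)cc1O[Si](C)(C)C(C)(C)C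
F5 | step 10 | 3,4-epoxide of F4, oxirane oxygen on the face opposite the C2 aryl group | COc1ccc([C@H]2Oc3cc(OC)c(CC=C(C)C)c(OC)c3[C@]4(O[Si](C)(C)C)O[C@H]24)cc1O[Si](C)(C)C(C)(C)C
F6 | step 10 | (2R,3R)-2-[3-(tert-butyldimethylsilyloxy)-4-methoxyphenyl]-3-hydroxy-5,7-dimethoxy-6-(3-methylbut-2-en-1-yl)-2,3-dihydro-4H-chromen-4-one | COc1ccc([C@H]2Oc3cc(OC)c(CC=C(C)C)c(OC)c3C(=O)[C@@H]2O)cc1O[Si](C)(C)C(C)(C)C
F7 | step 12 | (2R,3R)-3-(anilinooxy)-2-[3-(tert-butyldimethylsilyloxy)-4-methoxyphenyl]-5-hydroxy-7-methoxy-6-(3-methylbut-2-en-1-yl)-2,3-dihydro-4H-chromen-4-one | COc1ccc([C@H]2Oc3cc(OC)c(CC=C(C)C)c(O)c3C(=O)[C@@H]2ONc2ccccc2)cc1O[Si](C)(C)C(C)(C)C
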